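The vessel holds starting material at 0.80 M, takes reagent in portions up to 0.560 M, and is started with initiator from 10 mM in noon to 80 mM in summer.

| setting | ochre | noon | dawn | midnight | summer |
|---|---|---|---|---|---|
| starting material | 0.80 M | 0.80 M | 0.80 M | 0.80 M | 0.80 M |
| reagent | 0.84 M (in portions, 3) | 0.560 M (in portions, 3) | 0.560 M (in portions, 3) | 0.560 M (in portions, 3) | 0.560 M (in portions, 3) |
| initiator | 10 mM | 10 mM | 20 mM | 40 mM | 80 mM |
| remark | run made earlier; portions every 1.5 min | the portions of reagent follow each other after 1.5 min, the first at the start | the portions of reagent follow each other after 1.5 min, the first at the start | the portions of reagent follow each other after 1.5 min, the first at the start | the portions of reagent follow each other after 1.5 min, the first at the start |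
| time |  | 40 min | 40 min | 40 min | 40 min |

- ochre (time / min: product / %, starting material / %): 4.00: 85.8, 12.8; 8.00: 98.1, 0.5; 12.0: 98.6, 0; 15.0: 97.9, 0; 20.0: 97.8, 0; 25.0: 98.6, 0

(readings scatter by 0.3 percentage points)

- percent here means starting material units held: one ended chains B counts as two
- what is said of product includes idle adduct
- the analysis behind the earlier runs scatters by 0.3 percentage points, standard deviation
- candidate steps: reagent + product <-> idle adduct; reagent + first chain carrier <-> product + second chain carrier; starting material + second chain carrier -> released group + first chain carrier; initiator -> 2 initiating radical; starting material + initiating radical -> capped initiator + first chain carrier; 2 first chain carrier -> ended chains B; 2 second chain carrier -> ended chains A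
- the concentration of product that is asked is that of its free form alone
- "hardly changes" means that all values lie within two and a half points (for a concentration: within two and a half percent of the largest)
- no earlier run changes the charge of initiator; that part of a forecast is a guess

* [product] (only what is free in solution) at the end for noon, dawn, midnight, summer, in this order
* the shape of the row from first to last (falls, then rises / rises all the way / rises, then falls / hardly changes / falls all the way)

The quick number is 0.560 M of free product in noon, dawn, midnight and summer. Product takes one reagent and one starting material, so reagent is the limiting reagent, unless the initiator eats into the starting material. It can. One initiator gives two initiating radicals, each radical turns one starting material into first chain carrier, and two such carriers join as ended chains B, which hold two units. Summer, with the largest charge of initiator, is the hardest case: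

0.80 M − 0.560 M − 2 × 80 mM = 0.0800 M

That figure is the spare starting material: what stands over once the reagent charge has become product and each initiator has paid two units. In the ochre run the later readings fall short of the charge by 14.2 mM, less than the 20.0 mM this rule charges, but starting material in that run reads 0% from 12.0 min on, so the reckoning here keeps the full two units per initiator. Summer's spare stays above zero, so by this reckoning reagent remains the limit and the row stays flat, although no earlier run varies the initiator.

Time looks ample too. Ochre had 85.8% product at 4.00 min, more than the 70.0% needed here, and these flasks run 40 min.

The forecast that came with the request gives 0.555 M, 0.555 M, 0.555 M and 0.55 M, with the shape "hardly changes", on the ground that “Termination and initiation use starting material, not reagent.” Its last point lies slightly below this reckoning.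

The flasks give 0.560 M, 0.560 M, 0.560 M and 0.560 M, and the shape is "hardly changes".

    reagent + product ⇌ idle adduct, settled at all times (K = 0.770 L mol⁻¹)
    reagent + first chain carrier ⇌ product + second chain carrier (K = 1.90, k = 18000 L mol⁻¹ s⁻¹)
    starting material + second chain carrier → released group + first chain carrier (k = 2.60 × 10⁵ L mol⁻¹ s⁻¹)
    initiator → 2 initiating radical (k = 0.00370 s⁻¹)
    starting material + initiating radical → capped initiator + first chain carrier (k = 1.60 × 10⁵ L mol⁻¹ s⁻¹)
    2 first chain carrier → ended chains B (k = 1.00 × 10⁷ L mol⁻¹ s⁻¹)
    2 second chain carrier → ended chains A (k = 9.00 × 10⁸ L mol⁻¹ s⁻¹)

Noon at 40.0 min holds 0% idle adduct and 0% reagent. Summer's spare of 0.0800 M is 10.0% of the starting material charged, and summer ends with 10.1% of that charge. The same line for midnight gives 20.0%, and midnight ends with 20%.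

The numbers in the tables are simulated from invented constants; noise was put on by code.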